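Ring A of the benzofuran is made last, on a finished 2,5-disubstituted furan. A furyl(tert-alkyl)ketene and a siloxyalkyne are joined by [2+2] cycloaddition, 4π ring opening and 6π ring closure, which forms C4–C5, C6–C7 and C3a–C4 in one operation. The step exploits three features of ring A: the meta relation of the C4 and C6 oxygens, the lone hydrogen at C5, and the quaternary 1,1-dimethylallyl group on C7 beside C7a, which is carried in from an Ireland–Claisen rearrangement. Furan C3 is the only open site for the closure. The precursor is a racemic α-furyl acid chloride that bears the complete, MOM-protected diprenyl ring B.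

Key step: step 10

Assumption: (triisopropylsilyloxy)ethyne is not taken as a catalogue compound and is made in step 9 by the oxygenation–silylation used for substituted 1-siloxyalkynes; O-silylation of the unsubstituted ynolate is expected because the silyl triflate is bulky and hard.

Remarks on the design (MOM = methoxymethyl, TIPS = triisopropylsilyl):
(a) Deprotonation of the bis-MOM ether of 5-bromoresorcinol would occur between the two acetal oxygens. The prenyl groups are therefore placed beside bromine by electrophilic di-iodination and two iodine–magnesium exchanges, which the bromide survives.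
(b) The prenyl ester is made after the palladium step, because an allylic ester would ionize on zerovalent palladium.
(c) The acid chloride is made under neutral conditions, and the ketene is formed and freed from ammonium salt before the acid-sensitive ynol ether is added.
(d) The MOM ethers are removed before the silyl ether, so that the C6 oxygen beside the 1,1-dimethylallyl group stays masked while acid is present.

Step 1
Reactants: 1 5-bromoresorcinol (5-bromobenzene-1,3-diol)
Product: 2 1-bromo-3,5-bis(methoxymethoxy)benzene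
Conditions: MOMCl (2.5 equiv), i-Pr2NEt (3 equiv), CH2Cl2, 0 °C to rt
Reagents that add atoms: chloromethyl methyl ether, COCCl
Why: Base-mediated O-alkylation of both phenols with the α-chloro ether (acetal formation) gives a protecting group that tolerates the organomagnesium, palladium, enolate and thermal steps ahead and leaves under mild acid.

Step 2
Reactants: 2 1-bromo-3,5-bis(methoxymethoxy)benzene
Product: 3 3-bromo-2,4-diiodo-1,5-bis(methoxymethoxy)benzene
Conditions: NIS (2.3 equiv), MeCN, 0 °C to rt, dark
Reagents that add atoms: N-iodosuccinimide, O=C1CCC(=O)N1I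
Why: Electrophilic aromatic iodination should take place twice beside bromine, because each of these carbons is ortho to one acetal oxygen and para to the other whereas the carbon between the two MOM ethers is the most crowded, the pattern that dihalogenation of 5-substituted resorcinol diethers follows.

Step 3
Reactants: 3 3-bromo-2,4-diiodo-1,5-bis(methoxymethoxy)benzene; 4 prenyl bromide (1-bromo-3-methylbut-2-ene)
Product: 6 3-bromo-2-iodo-1,5-bis(methoxymethoxy)-4-(3-methylbut-2-enyl)benzene, via aryl Grignard reagent 5 (not isolated)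
Conditions: i-PrMgCl·LiCl (1.05 equiv), THF, −40 °C; then CuBr·SMe2 (10 mol%), 4 (1.2 equiv), −40 to −10 °C
Reagents that add atoms: none
Why: Iodine–magnesium exchange is far faster than bromine–magnesium exchange and stops after one iodine because the arylmagnesium formed is electron-rich, and the copper-catalysed allylic substitution of prenyl bromide by the aryl nucleophile then occurs at the primary carbon since attack at the fully substituted allyl terminus is hindered.

Step 4
Reactants: 6 3-bromo-2-iodo-1,5-bis(methoxymethoxy)-4-(3-methylbut-2-enyl)benzene; 4 prenyl bromide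
Product: 8 3-bromo-1,5-bis(methoxymethoxy)-2,4-bis(3-methylbut-2-enyl)benzene, via aryl Grignard reagent 7 (not isolated)
Conditions: i-PrMgCl·LiCl (1.15 equiv), THF, −30 °C; then CuBr·SMe2 (10 mol%), 4 (1.3 equiv), −30 to 0 °C
Reagents that add atoms: none
Why: The same halogen–magnesium exchange and copper-catalysed allylic substitution are repeated at the remaining iodide, which is activated by the flanking bromine and the chelating MOM ether, while the bromide stays in place for the coupling.

Step 5
Reactants: 8 3-bromo-1,5-bis(methoxymethoxy)-2,4-bis(3-methylbut-2-enyl)benzene; 9 methyl 2-(furan-2-yl)acetate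
Product: 10 methyl 2-[5-[3,5-bis(methoxymethoxy)-2,6-bis(3-methylbut-2-enyl)phenyl]furan-2-yl]acetate
Conditions: Pd(OAc)2 (5 mol%), PCy3·HBF4 (10 mol%), PivOH (30 mol%), K2CO3 (2 equiv), 9 (2 equiv), DMA, 100 °C
Reagents that add atoms: none
Why: Palladium-catalysed direct C–H arylation by concerted metalation–deprotonation should occur at C5, the only free α-position of the furan, with the electron-rich PCy3 ligand supporting oxidative addition of the doubly ortho-substituted bromide and the trisubstituted prenyl alkenes being poor partners for Heck insertion.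

Step 6
Reactants: 10 methyl 2-[5-[3,5-bis(methoxymethoxy)-2,6-bis(3-methylbut-2-enyl)phenyl]furan-2-yl]acetate; 11 prenol (3-methylbut-2-en-1-ol)
Product: 12 3-methylbut-2-enyl 2-[5-[3,5-bis(methoxymethoxy)-2,6-bis(3-methylbut-2-enyl)phenyl]furan-2-yl]acetate
Conditions: 11 (10 equiv), Ti(OiPr)4 (10 mol%), toluene, 100 °C, 4 Å molecular sieves (removal of MeOH)
Reagents that add atoms: none
Why: Titanate-catalysed transesterification is an equilibrium that excess prenol and removal of methanol push to the allylic ester under neutral conditions that leave the MOM ethers and the furan untouched.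

Step 7
Reactants: 12 3-methylbut-2-enyl 2-[5-[3,5-bis(methoxymethoxy)-2,6-bis(3-methylbut-2-enyl)phenyl]furan-2-yl]acetate
Product: 16 racemic 2-[5-[3,5-bis(methoxymethoxy)-2,6-bis(3-methylbut-2-enyl)phenyl]furan-2-yl]-3,3-dimethylpent-4-enoic acid, via lithium enolate 13 (not isolated), via silyl ketene acetal 14 (not isolated), via trimethylsilyl ester 15 (not isolated)
Conditions: LiN(i-Pr)2 (1.2 equiv), THF, −78 °C; TMSCl (1.5 equiv); −78 to 65 °C; then aq. citric acid
Reagents that add atoms: none
Why: Ireland–Claisen rearrangement, in which the furyl-stabilised ester enolate is silylated on oxygen and the ketene acetal undergoes a [3,3]-sigmatropic shift through a chair transition state that joins the α-carbon to the dimethyl-substituted allyl terminus, creates the quaternary carbon with its vinyl group, and the one new stereocenter is formed as a racemate that is erased when the ketene is made.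

Step 8
Reactants: 16 racemic 2-[5-[3,5-bis(methoxymethoxy)-2,6-bis(3-methylbut-2-enyl)phenyl]furan-2-yl]-3,3-dimethylpent-4-enoic acid
Product: 17 racemic 2-[5-[3,5-bis(methoxymethoxy)-2,6-bis(3-methylbut-2-enyl)phenyl]furan-2-yl]-3,3-dimethylpent-4-enoyl chloride
Conditions: 1-chloro-N,N,2-trimethylprop-1-en-1-amine (1.2 equiv), CH2Cl2, 0 °C to rt; concentrated and used crude
Reagents that add atoms: 1-chloro-N,N,2-trimethylprop-1-en-1-amine, CC(C)=C(Cl)N(C)C
Why: The α-chloroenamine turns the hindered acid into its chloride by nucleophilic acyl substitution through an acyloxyiminium ion and releases only a neutral amide, so the MOM ethers, the furan and the alkenes are not exposed to HCl.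

Step 9
Reactants: 18 acetylene (ethyne)
Product: 21 (triisopropylsilyloxy)ethyne, via lithium acetylide 19 (not isolated), via lithium ethynolate 20 (not isolated)
Conditions: 18 (excess), n-BuLi (1.0 equiv), THF, −78 °C; t-BuOOLi (from t-BuOOH and LiN(SiMe3)2, 1.1 equiv), −78 to −10 °C; TIPSOTf (1.2 equiv), −78 to 0 °C
Reagents that add atoms: tert-butyl hydroperoxide, CC(C)(C)OO; triisopropylsilyl trifluoromethanesulfonate, CC(C)[Si](C(C)C)(C(C)C)OS(=O)(=O)C(F)(F)F
Why: Electrophilic oxygenation of a lithium acetylide by lithium tert-butyl peroxide gives the ynolate, which the bulky and hard silyl triflate should capture at oxygen, the standard route from terminal alkynes to 1-siloxyalkynes, while excess acetylene at low temperature keeps the monolithium acetylide from disproportionating.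

Step 10
Reactants: 17 racemic 2-[5-[3,5-bis(methoxymethoxy)-2,6-bis(3-methylbut-2-enyl)phenyl]furan-2-yl]-3,3-dimethylpent-4-enoyl chloride; 21 (triisopropylsilyloxy)ethyne
Product: 26 2-[3,5-bis(methoxymethoxy)-2,6-bis(3-methylbut-2-enyl)phenyl]-7-(2-methylbut-3-en-2-yl)-6-(triisopropylsilyloxy)-1-benzofuran-4-ol, via furyl(tert-alkyl)ketene 22 (not isolated), via 3-siloxycyclobutenone 23 (not isolated), via dienylketene 24 (not isolated), via cyclohexadienone 25 (not isolated)
Conditions: Et3N (1.5 equiv), toluene, rt to 60 °C, Et3NHCl filtered off under Ar; then 21 (2 equiv), sealed tube, 80 to 110 °C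
Reagents that add atoms: none
Why: Proposed new method: dehydrochlorination of 17 gives the persistent ketene 22, whose carbonyl carbon is attacked by the nucleophilic CH carbon of 21 while the siloxy carbon bonds to the ketene α-carbon, so that [2+2] closure gives cyclobutenone 23 with oxygen destined for C6 and hydrogen for C5; the closest known type is the benzannulation of monosubstituted aryl- and vinylketenes with siloxyalkynes, which has not been shown for a ketene carrying both a tertiary alkyl group and a furan. Thermal conrotatory 4π opening of 23 should turn the bulky tertiary group outward and the furan inward, and because the opening is reversible only isomer 24, with the furan next to the new ketene, is drained. Ring A is then closed by a thermal disrotatory 6π electrocyclization in which the ketene carbon bonds to furan C3 (C3a–C4), and amine-assisted enolization of 25 restores aromaticity. No stereocenter survives, since the quaternary carbon of 23 and C3a of 25 are transient and racemic. The step needs regioselectivity in the cycloaddition, which the polarization of the ynol ether secures, and site selectivity in the closure, which is secured because C3 is the only unsubstituted carbon beside the ketene-bearing furan carbon. The crowded ketene should resist dimerization and acylation of the product phenol, and the triisopropylsilyl group slows the shift of silicon from oxygen to carbon in 21.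

Step 11
Reactants: 26 2-[3,5-bis(methoxymethoxy)-2,6-bis(3-methylbut-2-enyl)phenyl]-7-(2-methylbut-3-en-2-yl)-6-(triisopropylsilyloxy)-1-benzofuran-4-ol
Product: 27 5-[4-hydroxy-7-(2-methylbut-3-en-2-yl)-6-(triisopropylsilyloxy)-1-benzofuran-2-yl]-4,6-bis(3-methylbut-2-enyl)benzene-1,3-diol
Conditions: HCl (1.25 M in MeOH, 6 equiv), MeOH/THF, 0 °C to 40 °C
Reagents that add atoms: none
Why: Acid-catalysed acetal methanolysis removes both MOM ethers as dimethoxymethane under dilute conditions of the kind that ortho-prenyl phenols tolerate without chroman formation, while the hindered aryl silyl ether should persist and keep the C6 oxygen from adding to the neighbouring 1,1-dimethylallyl group.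

Step 12
Reactants: 27 5-[4-hydroxy-7-(2-methylbut-3-en-2-yl)-6-(triisopropylsilyloxy)-1-benzofuran-2-yl]-4,6-bis(3-methylbut-2-enyl)benzene-1,3-diol
Product: 28 2-[3,5-dihydroxy-2,6-bis(3-methylbut-2-enyl)phenyl]-7-(2-methylbut-3-en-2-yl)-1-benzofuran-4,6-diol (CNP0115465.0)
Conditions: TBAF (1.2 equiv), AcOH (1.2 equiv), THF, 0 °C, Ar
Reagents that add atoms: none
Why: Fluoride attacks silicon and releases the phenoxide (silyl ether cleavage driven by the Si–F bond) under buffered, non-acidic conditions that leave the three alkenes and the free phenols untouched.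

Compound list
1 | 5-bromoresorcinol (5-bromobenzene-1,3-diol) | Oc1cc(O)cc(Br)c1 | starting material
2 | 1-bromo-3,5-bis(methoxymethoxy)benzene | COCOc1cc(Br)cc(OCOC)c1 | intermediate
3 | 3-bromo-2,4-diiodo-1,5-bis(methoxymethoxy)benzene | COCOc1cc(OCOC)c(I)c(Br)c1I | intermediate
4 | prenyl bromide (1-bromo-3-methylbut-2-ene) | CC(C)=CCBr | starting material
5 | [2-bromo-3-iodo-4,6-bis(methoxymethoxy)phenyl]magnesium chloride (LiCl complex) | COCOc1cc(OCOC)c(I)c(Br)c1[Mg]Cl | intermediate
6 | 3-bromo-2-iodo-1,5-bis(methoxymethoxy)-4-(3-methylbut-2-enyl)benzene | COCOc1cc(OCOC)c(I)c(Br)c1CC=C(C)C | intermediate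
7 | [2-bromo-4,6-bis(methoxymethoxy)-3-(3-methylbut-2-enyl)phenyl]magnesium chloride (LiCl complex) | COCOc1cc(OCOC)c([Mg]Cl)c(Br)c1CC=C(C)C | intermediate
8 | 3-bromo-1,5-bis(methoxymethoxy)-2,4-bis(3-methylbut-2-enyl)benzene | COCOc1cc(OCOC)c(CC=C(C)C)c(Br)c1CC=C(C)C | intermediate
9 | methyl 2-(furan-2-yl)acetate | COC(=O)Cc1ccco1 | starting material
10 | methyl 2-[5-[3,5-bis(methoxymethoxy)-2,6-bis(3-methylbut-2-enyl)phenyl]furan-2-yl]acetate | COC(=O)Cc1ccc(-c2c(CC=C(C)C)c(OCOC)cc(OCOC)c2CC=C(C)C)o1 | intermediate
11 | prenol (3-methylbut-2-en-1-ol) | CC(C)=CCO | starting material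
12 | 3-methylbut-2-enyl 2-[5-[3,5-bis(methoxymethoxy)-2,6-bis(3-methylbut-2-enyl)phenyl]furan-2-yl]acetate | CC(C)=CCOC(=O)Cc1ccc(-c2c(CC=C(C)C)c(OCOC)cc(OCOC)c2CC=C(C)C)o1 | intermediate
13 | lithium 2-[5-[3,5-bis(methoxymethoxy)-2,6-bis(3-methylbut-2-enyl)phenyl]furan-2-yl]-1-(3-methylbut-2-enyloxy)ethenolate (enolate geometry not defined) | [Li+].[O-]C(OCC=C(C)C)=Cc1ccc(-c2c(CC=C(C)C)c(OCOC)cc(OCOC)c2CC=C(C)C)o1 | intermediate
14 | [2-[5-[3,5-bis(methoxymethoxy)-2,6-bis(3-methylbut-2-enyl)phenyl]furan-2-yl]-1-(3-methylbut-2-enyloxy)ethenoxy]trimethylsilane (E/Z mixture) | C[Si](C)(C)OC(OCC=C(C)C)=Cc1ccc(-c2c(CC=C(C)C)c(OCOC)cc(OCOC)c2CC=C(C)C)o1 | intermediate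
15 | racemic trimethylsilyl 2-[5-[3,5-bis(methoxymethoxy)-2,6-bis(3-methylbut-2-enyl)phenyl]furan-2-yl]-3,3-dimethylpent-4-enoate | C=CC(C)(C)C(C(=O)O[Si](C)(C)C)c1ccc(-c2c(CC=C(C)C)c(OCOC)cc(OCOC)c2CC=C(C)C)o1 | intermediate
16 | racemic 2-[5-[3,5-bis(methoxymethoxy)-2,6-bis(3-methylbut-2-enyl)phenyl]furan-2-yl]-3,3-dimethylpent-4-enoic acid | C=CC(C)(C)C(C(=O)O)c1ccc(-c2c(CC=C(C)C)c(OCOC)cc(OCOC)c2CC=C(C)C)o1 | intermediate
17 | racemic 2-[5-[3,5-bis(methoxymethoxy)-2,6-bis(3-methylbut-2-enyl)phenyl]furan-2-yl]-3,3-dimethylpent-4-enoyl chloride | C=CC(C)(C)C(C(=O)Cl)c1ccc(-c2c(CC=C(C)C)c(OCOC)cc(OCOC)c2CC=C(C)C)o1 | intermediate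
18 | acetylene (ethyne) | C#C | starting material
19 | lithium acetylide | [Li+].[C-]#C | intermediate
20 | lithium ethynolate | [Li+].[O-]C#C | intermediate
21 | (triisopropylsilyloxy)ethyne | C#CO[Si](C(C)C)(C(C)C)C(C)C | intermediate
22 | 2-[5-[3,5-bis(methoxymethoxy)-2,6-bis(3-methylbut-2-enyl)phenyl]furan-2-yl]-3,3-dimethylpenta-1,4-dien-1-one (ketene) | C=CC(C)(C)C(=C=O)c1ccc(-c2c(CC=C(C)C)c(OCOC)cc(OCOC)c2CC=C(C)C)o1 | intermediate
23 | racemic 4-[5-[3,5-bis(methoxymethoxy)-2,6-bis(3-methylbut-2-enyl)phenyl]furan-2-yl]-4-(2-methylbut-3-en-2-yl)-3-(triisopropylsilyloxy)cyclobut-2-en-1-one | C=CC(C)(C)C1(c2ccc(-c3c(CC=C(C)C)c(OCOC)cc(OCOC)c3CC=C(C)C)o2)C(=O)C=C1O[Si](C(C)C)(C(C)C)C(C)C | intermediate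
24 | (3E)-4-[5-[3,5-bis(methoxymethoxy)-2,6-bis(3-methylbut-2-enyl)phenyl]furan-2-yl]-5,5-dimethyl-3-(triisopropylsilyloxy)hepta-1,3,6-trien-1-one | C=CC(C)(C)/C(c1ccc(-c2c(CC=C(C)C)c(OCOC)cc(OCOC)c2CC=C(C)C)o1)=C(/C=C=O)O[Si](C(C)C)(C(C)C)C(C)C | intermediate
25 | racemic 2-[3,5-bis(methoxymethoxy)-2,6-bis(3-methylbut-2-enyl)phenyl]-7-(2-methylbut-3-en-2-yl)-6-(triisopropylsilyloxy)-3aH-1-benzofuran-4-one | C=CC(C)(C)C1=C2OC(-c3c(CC=C(C)C)c(OCOC)cc(OCOC)c3CC=C(C)C)=CC2C(=O)C=C1O[Si](C(C)C)(C(C)C)C(C)C | intermediate
26 | 2-[3,5-bis(methoxymethoxy)-2,6-bis(3-methylbut-2-enyl)phenyl]-7-(2-methylbut-3-en-2-yl)-6-(triisopropylsilyloxy)-1-benzofuran-4-ol | C=CC(C)(C)c1c(O[Si](C(C)C)(C(C)C)C(C)C)cc(O)c2cc(-c3c(CC=C(C)C)c(OCOC)cc(OCOC)c3CC=C(C)C)oc12 | intermediate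
27 | 5-[4-hydroxy-7-(2-methylbut-3-en-2-yl)-6-(triisopropylsilyloxy)-1-benzofuran-2-yl]-4,6-bis(3-methylbut-2-enyl)benzene-1,3-diol | C=CC(C)(C)c1c(O[Si](C(C)C)(C(C)C)C(C)C)cc(O)c2cc(-c3c(CC=C(C)C)c(O)cc(O)c3CC=C(C)C)oc12 | intermediate
28 | 2-[3,5-dihydroxy-2,6-bis(3-methylbut-2-enyl)phenyl]-7-(2-methylbut-3-en-2-yl)-1-benzofuran-4,6-diol (CNP0115465.0, no stereocenter) | C=CC(C)(C)c1c(O)cc(O)c2cc(-c3c(CC=C(C)C)c(O)cc(O)c3CC=C(C)C)oc12 | target

Total step count: 12 (steps 1–8 and 10–12 in line, step 9 as a one-step side branch).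
Longest linear sequence: 11 steps, from 5-bromoresorcinol.

Steps most likely to fail

1. The benzannulation (step 10). The cycloaddition of the crowded ketene may be slower than the thermal shift of silicon from oxygen to carbon in the ynol ether. The cyclobutenone may also stall, either by opening with the furan turned outward or by a [3,3] shift of its allyl group. The fallback uses the established form of the same annulation, with a monosubstituted hetarylketene, and installs the C7 group afterwards; it sets out from 10 and returns at 28.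
 - Ester 10 would be saponified (LiOH, THF/H2O) to 2-[5-[3,5-bis(methoxymethoxy)-2,6-bis(3-methylbut-2-enyl)phenyl]furan-2-yl]acetic acid F1.
 - The chloroenamine of step 8 would convert F1 into the acid chloride F2.
 - Slow addition of F2 to Et3N and 21 in toluene at 80 °C should generate the monosubstituted furylketene F3 and carry it through the cascade to the C7-unsubstituted 2-aryl-6-(triisopropylsilyloxy)-1-benzofuran-4-ol F4.
 - Protection of the C4 phenol (MOMCl, i-Pr2NEt) would give the tris-MOM silyl ether F5.
 - CsF and prenyl bromide 4 in DMF would exchange the silyl group for a prenyl group in one flask and give the C6 prenyl ether F6.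
 - Aromatic Claisen rearrangement (N,N-diethylaniline, 180 °C, or Eu(fod)3 as catalyst at lower temperature) should deliver the allyl unit with inversion, as the 1,1-dimethylallyl group, to C7. This is the ortho carbon across the C6–C7 bond of higher double-bond character, as with 2-naphthyl and 7-coumarinyl allyl ethers. The product is the 7-(2-methylbut-3-en-2-yl)-6-hydroxy tris-MOM ether F7.
 - The acid conditions of step 11 would then remove the three MOM groups and give 28.

2. The direct arylation (step 5). Oxidative addition and the metalation–deprotonation step may both be slow for a bromide flanked by two prenyl groups, which would allow hydrodebromination and catalyst decay to take over. The fallback sets out from 9 and returns at 10. Iridium-catalysed C–H borylation of 9 ([Ir(OMe)(cod)]2, 4,4′-di-tert-butyl-2,2′-bipyridine, B2pin2, THF, rt to 50 °C) should occur at the free α-position and give methyl 2-[5-(4,4,5,5-tetramethyl-1,3,2-dioxaborolan-2-yl)furan-2-yl]acetate F8. Suzuki–Miyaura coupling of F8 with bromide 8 (Pd(OAc)2, SPhos, K3PO4, toluene/H2O, 80 °C), a catalyst system suited to doubly ortho-substituted halides, would give 10.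

3. The MOM cleavage (step 11). Protonation of a prenyl alkene next to a freed ring B phenol may lead to chroman formation, and the methoxymethyl cation may alkylate the electron-rich rings. The fallback avoids protic acid; it sets out from 26 and returns at 28. TMSOTf and 2,2′-bipyridyl in CH2Cl2 at 0 °C convert aryl MOM ethers into aryl trimethylsilyl ethers and would also silylate the free C4 phenol, which should give the tetrasilyl ether F9 (three trimethylsilyl groups and the triisopropylsilyl group). The fluoride conditions of step 12, with more TBAF and AcOH, would then remove all four silyl groups in one operation and give 28 without passing through 27.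

Further compounds
F1 | step 10 | 2-[5-[3,5-bis(methoxymethoxy)-2,6-bis(3-methylbut-2-enyl)phenyl]furan-2-yl]acetic acid | OC(=O)Cc1ccc(-c2c(CC=C(C)C)c(OCOC)cc(OCOC)c2CC=C(C)C)o1
F2 | step 10 | 2-[5-[3,5-bis(methoxymethoxy)-2,6-bis(3-methylbut-2-enyl)phenyl]furan-2-yl]acetyl chloride | ClC(=O)Cc1ccc(-c2c(CC=C(C)C)c(OCOC)cc(OCOC)c2CC=C(C)C)o1
F3 | step 10 | 2-[5-[3,5-bis(methoxymethoxy)-2,6-bis(3-methylbut-2-enyl)phenyl]furan-2-yl]ethenone (ketene) | O=C=Cc1ccc(-c2c(CC=C(C)C)c(OCOC)cc(OCOC)c2CC=C(C)C)o1
F4 | step 10 | 2-[3,5-bis(methoxymethoxy)-2,6-bis(3-methylbut-2-enyl)phenyl]-6-(triisopropylsilyloxy)-1-benzofuran-4-ol | Oc1cc(O[Si](C(C)C)(C(C)C)C(C)C)cc2oc(-c3c(CC=C(C)C)c(OCOC)cc(OCOC)c3CC=C(C)C)cc12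
F5 | step 10 | [2-[3,5-bis(methoxymethoxy)-2,6-bis(3-methylbut-2-enyl)phenyl]-4-(methoxymethoxy)-1-benzofuran-6-yl]oxy-triisopropylsilane | COCOc1cc(O[Si](C(C)C)(C(C)C)C(C)C)cc2oc(-c3c(CC=C(C)C)c(OCOC)cc(OCOC)c3CC=C(C)C)cc12
F6 | step 10 | 2-[3,5-bis(methoxymethoxy)-2,6-bis(3-methylbut-2-enyl)phenyl]-4-(methoxymethoxy)-6-(3-methylbut-2-enyloxy)-1-benzofuran | COCOc1cc(OCC=C(C)C)cc2oc(-c3c(CC=C(C)C)c(OCOC)cc(OCOC)c3CC=C(C)C)cc12
F7 | step 10 | 2-[3,5-bis(methoxymethoxy)-2,6-bis(3-methylbut-2-enyl)phenyl]-4-(methoxymethoxy)-7-(2-methylbut-3-en-2-yl)-1-benzofuran-6-ol | C=CC(C)(C)c1c(O)cc(OCOC)c2cc(-c3c(CC=C(C)C)c(OCOC)cc(OCOC)c3CC=C(C)C)oc12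
F8 | step 5 | methyl 2-[5-(4,4,5,5-tetramethyl-1,3,2-dioxaborolan-2-yl)furan-2-yl]acetate | COC(=O)Cc1ccc(B2OC(C)(C)C(C)(C)O2)o1
F9 | step 11 | [2-[3,5-bis(trimethylsilyloxy)-2,6-bis(3-methylbut-2-enyl)phenyl]-7-(2-methylbut-3-en-2-yl)-4-(trimethylsilyloxy)-1-benzofuran-6-yl]oxy-triisopropylsilane | C=CC(C)(C)c1c(O[Si](C(C)C)(C(C)C)C(C)C)cc(O[Si](C)(C)C)c2cc(-c3c(CC=C(C)C)c(O[Si](C)(C)C)cc(O[Si](C)(C)C)c3CC=C(C)C)oc12
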